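**Plan**

- Numbering of the quinone ring: C1 (C=O next to C–OH), C2 (C–OH), C3 (C–hexadecyl), C4 (C=O), C5 (C–OMe), C6 (C–H).
- Retrosynthesis: O2–H is masked as a benzyl ether; then O5–CH3 and the two ring bonds C1–C6 and C5–C6 are cut. This works because C6 is the only ring CH and lies between the carbonyl-level carbons C1 and C5: removing it leaves the five-membered ring C1–C2–C3–C4–C5 as a cyclopentene-1,2,3-trione (C1, C5, C4 = C=O) that already carries C2–OBn and C3–hexadecyl.
- That five-membered ring is cut at C2–C3 and C1–C5 into nonadecan-2-one (C3, C4, C5 and the chain) and diethyl oxalate (C1, C2); the C5 carbonyl comes from oxidation of the ring CH2.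
- Forward: Claisen/Dieckmann closure of the five-membered ring, deethoxalylation, O-benzylation of the enol, CH2 → C=O by diazo transfer and dimethyldioxirane, diazomethane enlargement of the five- to the six-membered ring with methylation of O5, then hydrogenolysis and air oxidation to free O2–H.
- Stereochemistry: none to set; the target has no stereocentre and no stereogenic double bond.

Key step: step 6

Remark: the target is achiral, so the demand for a single enantiomer is met by the compound itself.
Remark: diazomethane (9) is used as a dried ethereal solution distilled beforehand from commercial N-methyl-N-nitroso-p-toluenesulfonamide and KOH, and is counted as a reagent-grade starting material.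

**Route**

Step 1
Reactants: 1 nonadecan-2-one; 2 diethyl oxalate
Product: 3 ethyl 2-(4-hexadecyl-3-hydroxy-2,5-dioxocyclopent-3-en-1-yl)-2-oxoacetate (ring enol of 5-ethoxalyl-3-hexadecylcyclopentane-1,2,4-trione; racemic, enolisable centre)
Conditions: 2 (2.2 equiv), NaOEt (2.2 equiv), EtOH/toluene, 0 °C to reflux; then cold 2 M HCl
Reagents that add atoms: diethyl oxalate, CCOC(=O)C(=O)OCC
Why: Crossed Claisen condensations of both α-positions of the methyl ketone with one oxalate close the five-membered 1,2,4-trione ring (Claisen/Dieckmann) and a second oxalate C-acylates the remaining ring methylene, the stabilised polyenolate driving the cascade as in the classical preparation of 3-alkylcyclopentane-1,2,4-triones from 2-alkanones.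

Step 2
Reactants: 3 ethyl 2-(4-hexadecyl-3-hydroxy-2,5-dioxocyclopent-3-en-1-yl)-2-oxoacetate
Product: 4 3-hexadecylcyclopentane-1,2,4-trione (drawn as its enol, 5-hexadecyl-4-hydroxycyclopent-4-ene-1,3-dione)
Conditions: 2 M HCl, dioxane, reflux
Reagents that add atoms: none
Why: Acid hydrolysis of the side-chain ester followed by hydrolytic retro-Claisen cleavage of the exocyclic C–C bond (deethoxalylation) should expel oxalic acid and leave the ring trione, the standard second stage of this trione synthesis.

Step 3
Reactants: 4 3-hexadecylcyclopentane-1,2,4-trione; 5 benzyl alcohol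
Product: 6 4-(benzyloxy)-5-hexadecylcyclopent-4-ene-1,3-dione
Conditions: BnOH (1.5 equiv), TsOH·H2O (5 mol %), toluene, reflux, Dean–Stark
Reagents that add atoms: benzyl alcohol, OCc1ccccc1
Why: Acid-catalysed enol etherification of the cyclic β-diketone enol (a vinylogous Fischer esterification driven by azeotropic water removal) is reversible and should settle on the more stable cross-conjugated ene-dione ether at the oxalate-derived oxygen (future O2) without the C-benzylation that a benzyl halide and base would invite, and even the other O-benzyl regioisomer would lead to the same trione 8 once the ring CH2 is oxidised.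

Step 4
Reactants: 6 4-(benzyloxy)-5-hexadecylcyclopent-4-ene-1,3-dione
Product: 7 4-(benzyloxy)-2-diazo-5-hexadecylcyclopent-4-ene-1,3-dione
Conditions: p-ABSA (1.1 equiv), Et3N, MeCN, 0 °C to rt
Reagents that add atoms: 4-acetamidobenzenesulfonyl azide (p-ABSA), CC(=O)Nc1ccc(cc1)S(=O)(=O)N=[N+]=[N-]
Why: Regitz diazo transfer from a sulfonyl azide to the ring methylene flanked by both ketones is routine for cyclic 1,3-diones such as indane-1,3-dione, and the enol ether and benzyl group are inert to the azide and the amine.

Step 5
Reactants: 7 4-(benzyloxy)-2-diazo-5-hexadecylcyclopent-4-ene-1,3-dione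
Product: 8 4-(benzyloxy)-5-hexadecylcyclopent-4-ene-1,2,3-trione
Conditions: DMDO (1.2 equiv, acetone), CH2Cl2, 0 °C to rt; evaporation under dry N2, used at once
Reagents that add atoms: dimethyldioxirane, CC1(C)OO1
Why: Oxygen-atom transfer from dimethyldioxirane to the diazo carbon with loss of N2 is the established neutral, anhydrous conversion of 2-diazo-1,3-dicarbonyl compounds into vicinal tricarbonyls, and it leaves only acetone so the moisture-sensitive trione is obtained unhydrated.

Step 6
Reactants: 8 4-(benzyloxy)-5-hexadecylcyclopent-4-ene-1,2,3-trione; 9 diazomethane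
Product: 11 2-(benzyloxy)-3-hexadecyl-5-methoxycyclohexa-2,5-diene-1,4-dione, via hydroxyquinone 10 (not isolated)
Conditions: CH2N2 (2.3 equiv, dry Et2O), Et2O/CH2Cl2, −20 to 0 °C; AcOH quench
Reagents that add atoms: diazomethane, C=[N+]=[N-]
Why: The nucleophilic carbon of diazomethane adds to the central ketone C5 of the vicinal trione (the most electrophilic carbonyl, as in indane-1,2,3-trione) or to C1, and the diazonium alkoxide loses N2 with 1,2-shift of the neighbouring ketonic acyl carbon, which in either case places the new CH2 between C1 and C5 (new bonds C1–C6 and C5–C6). The closest known reaction is the diazoalkane homologation (Büchner–Curtius–Schlotterbeck reaction) of cyclic vicinal triketones, by which indane-1,2,3-trione is enlarged to 2-hydroxy-1,4-naphthoquinone and its methyl ether. The six-membered ring is therefore closed by ring enlargement, a 1,2-migration of the C1–C5 ring bond onto the inserted carbon, and not by an end-to-end cyclisation; the cyclohexenetrione so formed enolises at once to hydroxyquinone 10, whose vinylogous-acid OH at C5 is O-methylated by the second equivalent of diazomethane. No stereocentre is created. The selectivity needed is insertion into C1–C5 rather than C4–C5 and acyl shift rather than oxirane closure: the benzyl enol ether at O2 turns C4=O into a vinylogous ester, which is the least electrophilic carbonyl and, like ester and amide carbonyls in other 1,2-carbonyl shifts, should be a much poorer migrating group than the ketonic C1 acyl, and no Lewis acid is used because it would bind and activate that basic C4 oxygen. Low temperature, a salt-free ethereal medium and a limited excess of reagent should suppress spiro-oxirane formation and dipolar addition of diazomethane to the C5=C6 bond of the product.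

Step 7
Reactants: 11 2-(benzyloxy)-3-hexadecyl-5-methoxycyclohexa-2,5-diene-1,4-dione
Product: 14 3-hexadecyl-2-hydroxy-5-methoxycyclohexa-2,5-diene-1,4-dione (target), via benzyloxyhydroquinone 12 (not isolated), via benzenetriol 13 (not isolated)
Conditions: H2 (1 atm), 10% Pd/C, EtOAc, rt; filtration under Ar; then air, rt
Reagents that add atoms: none
Why: Catalytic hydrogenation first reduces the quinone to the hydroquinone and then cleaves the benzyl aryl ether by hydrogenolysis, and the electron-rich benzenetriol should autoxidise in air back to the hydroxy-p-quinone (the usual reduce–reoxidise debenzylation of benzyloxyquinones) while the O5 methyl ether and the alkyl chain are unaffected.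

**Compound list**

1 | nonadecan-2-one | CCCCCCCCCCCCCCCCCC(C)=O | starting material
2 | diethyl oxalate | CCOC(=O)C(=O)OCC | starting material
3 | ethyl 2-(4-hexadecyl-3-hydroxy-2,5-dioxocyclopent-3-en-1-yl)-2-oxoacetate (racemic, enolisable centre) | CCCCCCCCCCCCCCCCC1=C(O)C(=O)C(C(=O)C(=O)OCC)C1=O | intermediate
4 | 3-hexadecylcyclopentane-1,2,4-trione (as enol, 5-hexadecyl-4-hydroxycyclopent-4-ene-1,3-dione) | CCCCCCCCCCCCCCCCC1=C(O)C(=O)CC1=O | intermediate
5 | benzyl alcohol | OCc1ccccc1 | starting material
6 | 4-(benzyloxy)-5-hexadecylcyclopent-4-ene-1,3-dione | CCCCCCCCCCCCCCCCC1=C(OCc2ccccc2)C(=O)CC1=O | intermediate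
7 | 4-(benzyloxy)-2-diazo-5-hexadecylcyclopent-4-ene-1,3-dione | CCCCCCCCCCCCCCCCC1=C(OCc2ccccc2)C(=O)C(=[N+]=[N-])C1=O | intermediate
8 | 4-(benzyloxy)-5-hexadecylcyclopent-4-ene-1,2,3-trione | CCCCCCCCCCCCCCCCC1=C(OCc2ccccc2)C(=O)C(=O)C1=O | intermediate
9 | diazomethane | C=[N+]=[N-] | starting material
10 | 2-(benzyloxy)-3-hexadecyl-5-hydroxycyclohexa-2,5-diene-1,4-dione | CCCCCCCCCCCCCCCCC1=C(OCc2ccccc2)C(=O)C=C(O)C1=O | intermediate
11 | 2-(benzyloxy)-3-hexadecyl-5-methoxycyclohexa-2,5-diene-1,4-dione | CCCCCCCCCCCCCCCCC1=C(OCc2ccccc2)C(=O)C=C(OC)C1=O | intermediate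
12 | 2-(benzyloxy)-3-hexadecyl-5-methoxybenzene-1,4-diol | CCCCCCCCCCCCCCCCc1c(OCc2ccccc2)c(O)cc(OC)c1O | intermediate
13 | 3-hexadecyl-5-methoxybenzene-1,2,4-triol | CCCCCCCCCCCCCCCCc1c(O)c(O)cc(OC)c1O | intermediate
14 | 3-hexadecyl-2-hydroxy-5-methoxycyclohexa-2,5-diene-1,4-dione | CCCCCCCCCCCCCCCCC1=C(O)C(=O)C=C(OC)C1=O | target

**Step count and risks**

Total step count: 7. Longest linear sequence: 7 steps (from nonadecan-2-one).

Steps most likely to fail:

1. Step 6 (ring enlargement). The diazonium alkoxide may close to a spiro-oxirane instead of undergoing acyl shift, the C4–C5 bond may migrate in place of C1–C5, or surplus diazomethane may add as a dipole to the C5=C6 bond of the quinone once it has formed. The fallback performs the same C1–C6/C5–C6 insertion in separate, individually controllable operations with a diazoacetate. Setting out from 8, DBU-catalysed aldol-type addition of tert-butyl diazoacetate (MeCN, 0 °C) to the central ketone should give tert-butyl 2-[3-(benzyloxy)-4-hexadecyl-1-hydroxy-2,5-dioxocyclopent-3-en-1-yl]-2-diazoacetate F1 (racemic). Rh2(OAc)4 (cat., CH2Cl2, rt) then releases N2, and the rhodium carbenoid takes up the adjacent ketonic acyl by 1,2-shift, the ring enlargement known for isatin-derived diazo carbinols, to give tert-butyl 5-(benzyloxy)-4-hexadecyl-2-hydroxy-3,6-dioxocyclohexa-1,4-diene-1-carboxylate F2; no oxirane pathway exists and no free diazomethane meets the quinone. TFA in CH2Cl2 cleaves the tert-butyl ester and the vinylogous β-keto acid decarboxylates on gentle warming to hydroxyquinone 10, which is methylated with Me2SO4/K2CO3 in acetone, so the sequence comes back to the route at 11.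

2. Step 3 (enol etherification). Etherification may occur at the other enol oxygen, or both oxygens may react, giving a mixture that cannot be taken cleanly through the diazo transfer. The fallback uses the fact that only one 4-alkoxy-5-alkylcyclopentene-1,2,3-trione exists. Setting out from 4, the regioisomeric ether 4-(benzyloxy)-3-hexadecylcyclopent-3-ene-1,2-dione F3, alone or mixed with 6, is subjected to Riley oxidation (SeO2, dioxane, 90 °C). This oxidises the ketone α-methylene of either isomer to a carbonyl, and azeotropic removal of the water formed returns the route at 8, bypassing steps 4 and 5.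

3. Step 5 (diazo to ketone). Oxygen transfer from the dioxirane may also reach the enol-ether double bond or the benzylic C–H, or the central carbonyl may hydrate and decompose during isolation. The fallback is the enaminone cleavage route to vicinal tricarbonyls. Setting out from 6, condensation with N,N-dimethylformamide dimethyl acetal (toluene, rt to 60 °C) should give (Z)-4-(benzyloxy)-2-[(dimethylamino)methylidene]-5-hexadecylcyclopent-4-ene-1,3-dione F4 (geometry immaterial; the Z form is listed). Its electron-rich enamine double bond is cleaved by singlet oxygen (O2, hν, tetraphenylporphyrin, CH2Cl2, −78 °C) to give the trione and DMF, rejoining the route at 8.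

**Further compounds**

F1 | step 6 | tert-butyl 2-[3-(benzyloxy)-4-hexadecyl-1-hydroxy-2,5-dioxocyclopent-3-en-1-yl]-2-diazoacetate (racemic) | CCCCCCCCCCCCCCCCC1=C(OCc2ccccc2)C(=O)C(O)(C(=[N+]=[N-])C(=O)OC(C)(C)C)C1=O
F2 | step 6 | tert-butyl 5-(benzyloxy)-4-hexadecyl-2-hydroxy-3,6-dioxocyclohexa-1,4-diene-1-carboxylate | CCCCCCCCCCCCCCCCC1=C(OCc2ccccc2)C(=O)C(C(=O)OC(C)(C)C)=C(O)C1=O
F3 | step 3 | 4-(benzyloxy)-3-hexadecylcyclopent-3-ene-1,2-dione | CCCCCCCCCCCCCCCCC1=C(OCc2ccccc2)CC(=O)C1=O
F4 | step 5 | (Z)-4-(benzyloxy)-2-[(dimethylamino)methylidene]-5-hexadecylcyclopent-4-ene-1,3-dione | CN(C)/C=C1/C(=O)C(CCCCCCCCCCCCCCCC)=C(OCc2ccccc2)C1=O
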